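Labdane numbering is used (C1–C20). Everything rests on forming the ring-fusion bond C5–C10 while closing ring A. The key step exploits the 1,5-relation of the C9 and C7 oxygens across C10–C5 and the C19 hydroxymethyl on C4: O19 is tied to C7 as a temporary unsaturated δ-lactone. Base-induced 6-exo Michael addition of the C10 ketone enolate to lactone carbon C5 closes ring A and sets C5 and C10; in the same flask methoxide opens the lactone and a Dieckmann condensation (C7–C8) closes ring B, releasing the C19 alcohol. The precursor is a geraniol-derived keto lactone whose only fixed stereocentre is quaternary C4.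

Key step: step 9

Remark on the chemistry (assumption): the target is taken as a normal-series labdane. Ring A is C1–C5/C10 and ring B is C5–C10; C11 and C12 are the CH2CH2 of the spiro tetrahydrofuran, C13 the bis-spiro carbon, C14=C15 the enol ether and C16 its OCH2. C17 is the methyl on C8, C18 the α-methyl and C19 the β-CH2OH on C4, C20 the methyl on C10; β is the face of C20. Compounds 1, 8 and 18 and all reagents are taken as commercial.

**Route**

Step 1
Reactants: 1 geraniol
Product: 2 (2R,3R)-2,3-epoxygeraniol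
Conditions: Ti(OiPr)4 (5 mol %), D-(−)-diethyl tartrate (6 mol %), t-BuOOH, 4 Å molecular sieves, CH2Cl2, −20 °C
Reagents that add atoms: tert-butyl hydroperoxide, CC(C)(C)OO
Why: Sharpless asymmetric epoxidation of the allylic alcohol alkene only; the D-(−)-tartrate delivers oxygen to the face that gives the (2R,3R)-epoxide, whose tertiary carbon becomes C4.

Step 2
Reactants: 2 (2R,3R)-2,3-epoxygeraniol
Product: 3 silyl ether of 2
Conditions: t-BuMe2SiCl, imidazole, DMF, 0 °C to rt
Reagents that add atoms: tert-butyldimethylsilyl chloride, CC(C)(C)[Si](C)(C)Cl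
Why: Standard silylation of the primary alcohol, which supplies the migrating siloxymethyl group for the next step.

Step 3
Reactants: 3 silyl ether of 2
Product: 4 (2R)-2-[(tert-butyldimethylsilyloxy)methyl]-2,6-dimethylhept-5-enal
Conditions: MeAl(OAr)2 (2 equiv; Ar = 4-bromo-2,6-di-tert-butylphenyl; from Me3Al and ArOH), CH2Cl2, −78 to −20 °C
Reagents that add atoms: none
Why: Yamamoto–Maruoka rearrangement of an epoxy silyl ether: the bulky aluminium Lewis acid opens the epoxide at the tertiary carbon and the siloxymethyl group migrates anti to the leaving oxygen, so the epoxide chirality is transferred with inversion into the quaternary centre C4 carrying C18, C19 and the aldehyde (future C5).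

Step 4
Reactants: 4 (2R)-2-[(tert-butyldimethylsilyloxy)methyl]-2,6-dimethylhept-5-enal
Product: 6 (5S)-5-methyl-5-(4-methylpent-3-enyl)-5,6-dihydro-2H-pyran-2-one, via Z-enoate 5 (not isolated)
Conditions: (CF3CH2O)2P(O)CH2CO2Me, KN(SiMe3)2, 18-crown-6, THF, −78 °C; then aq. HF, MeCN, rt
Reagents that add atoms: methyl bis(2,2,2-trifluoroethyl)phosphonoacetate, COC(=O)CP(=O)(OCC(F)(F)F)OCC(F)(F)F
Why: Still–Gennari olefination should give the (Z)-enoate, and desilylation lets the δ-hydroxy (Z)-ester lactonise, which installs the temporary O19–C7 lactone (any E-isomer cannot cyclise and is removed).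

Step 5
Reactants: 6 (5S)-5-methyl-5-(4-methylpent-3-enyl)-5,6-dihydro-2H-pyran-2-one
Product: 7 3-[(3S)-3-methyl-6-oxo-3,6-dihydro-2H-pyran-3-yl]propanal
Conditions: O3, CH2Cl2/pyridine, −78 °C (Sudan red end point); Me2S
Reagents that add atoms: ozone, [O-][O+]=O
Why: Ozonolysis is chemoselective for the electron-rich trisubstituted alkene over the conjugated, electron-poor lactone alkene.

Step 6
Reactants: 8 2-bromopentan-3-one
Product: 10 2-(triphenylphosphoranylidene)pentan-3-one, via phosphonium bromide 9 (not isolated)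
Conditions: PPh3, toluene, 80 °C; then aq. NaOH, CH2Cl2
Reagents that add atoms: triphenylphosphine, c1ccc(cc1)P(c1ccccc1)c1ccccc1
Why: SN2 quaternisation of triphenylphosphine by the α-bromo ketone and deprotonation give the stabilised keto ylide that carries C10, C20, C9, C8 and C17.

Step 7
Reactants: 7 3-[(3S)-3-methyl-6-oxo-3,6-dihydro-2H-pyran-3-yl]propanal; 10 2-(triphenylphosphoranylidene)pentan-3-one
Product: 11 (5S)-5-methyl-5-[(3E)-4-methyl-5-oxohept-3-enyl]-5,6-dihydro-2H-pyran-2-one
Conditions: toluene, 90 °C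
Reagents that add atoms: none
Why: Wittig reaction of a stabilised ylide with an unhindered aldehyde should give the (E)-trisubstituted enone and leaves the lactone untouched.

Step 8
Reactants: 11 (5S)-5-methyl-5-[(3E)-4-methyl-5-oxohept-3-enyl]-5,6-dihydro-2H-pyran-2-one
Product: 12 (5S)-5-methyl-5-(4-methyl-5-oxoheptyl)-5,6-dihydro-2H-pyran-2-one (both epimers at the CHMe carbon)
Conditions: [(Ph3P)CuH]6 (0.4 equiv), degassed benzene, H2O (3 equiv), rt
Reagents that add atoms: none
Why: Conjugate reduction with the copper hydride hexamer should take the ketone-conjugated alkene and spare the lactone alkene, whose β-carbon is neopentylic; the new CHMe centre is inconsequential because it is enolised in step 9.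

Step 9
Reactants: 12 (5S)-5-methyl-5-(4-methyl-5-oxoheptyl)-5,6-dihydro-2H-pyran-2-one
Product: 15 19-hydroxy-11,12,13,14,15,16-hexanorlabdane-7,9-dione (trans-decalin isolated as the 7-enol), via Michael adduct 13 (not isolated), via hydroxy ester 14 (not isolated)
Conditions: t-BuOK (0.3 equiv), THF/t-BuOH, −20 to 0 °C; then NaOMe, MeOH, 60 °C; aq. HCl
Reagents that add atoms: none
Why: Catalytic t-BuOK equilibrates the ketone enolates and only the C10 enolate can reach the acceptor, so it adds to the lactone β-carbon C5 to form C5–C10; once ring A is closed, methoxide opens the lactone to hydroxy ester 14 and the C8 enolate of the ethyl ketone attacks the ester carbonyl C7, the resulting 2-methyl-1,3-dione enolate making the sequence irreversible. The closest known chemistry is the Stork intramolecular ketone–enoate Michael addition coupled to the Michael–Claisen (dimedone-type) synthesis of cyclohexane-1,3-diones, the second stage being the textbook Dieckmann closure of a 5-oxoheptanoate. Ring A closes 6-exo-trig (Michael addition) and ring B closes 6-exo-trig (acyl substitution at C7). C5 is controlled by quaternary C4, because the three-carbon tether can deliver C10 only to the lactone face it occupies, giving the cis-fused lactone in which H5 and the C18 methyl are cis and C19 is axial on ring A; C10 is controlled in the chair-like transition state, where the bulky enolate terminus (C9 bearing OK and ethyl) should take the outside position anti to C4 and the small methyl sits over the lactone ring, so that the C9 acyl group and the C6 arm end up trans-diequatorial. The step needs enolate regioselection (secured by ring size, since the C8 enolate would have to close an eight-membered ring), trans over cis ring fusion (secured by the lactone shielding one quadrant in the cold Michael stage) and lactone opening before acylation (a trans-fused decalin cannot keep the C19–O–C7 bridge; secured by methoxide).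

Step 10
Reactants: 15 19-hydroxy-11,12,13,14,15,16-hexanorlabdane-7,9-dione
Product: 16 19-hydroxy-7-methoxy-11,12,13,14,15,16-hexanorlabd-7-en-9-one
Conditions: MeOH, TsOH·H2O (cat.), 3 Å molecular sieves, 40 °C
Reagents that add atoms: methanol, CO
Why: Acid-catalysed enol ether formation should occur at the less hindered C7 carbonyl (C9 is flanked by quaternary C10), which leaves the C9 carbonyl for the 1,2-addition; the minor regioisomer can be hydrolysed back to 15.

Step 11
Reactants: 16 19-hydroxy-7-methoxy-11,12,13,14,15,16-hexanorlabd-7-en-9-one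
Product: 17 19-(tert-butyldimethylsilyloxy)-7-methoxy-11,12,13,14,15,16-hexanorlabd-7-en-9-one
Conditions: t-BuMe2SiCl, imidazole, DMF, rt
Reagents that add atoms: tert-butyldimethylsilyl chloride, CC(C)(C)[Si](C)(C)Cl
Why: Silylation protects the C19 alcohol against the organolithium, the oxidant and the acylation that follow.

Step 12
Reactants: 18 2-methylenepropane-1,3-diol
Product: 19 2-[(tert-butyldimethylsilyloxy)methyl]prop-2-en-1-ol
Conditions: NaH (1 equiv), THF, 0 °C; t-BuMe2SiCl (1 equiv)
Reagents that add atoms: tert-butyldimethylsilyl chloride, CC(C)(C)[Si](C)(C)Cl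
Why: Monosilylation of a symmetrical diol through its sparingly soluble mono-alkoxide differentiates the future C16 (silylated) and C14 (free) arms.

Step 13
Reactants: 19 2-[(tert-butyldimethylsilyloxy)methyl]prop-2-en-1-ol
Product: 20 (R)-{2-[(tert-butyldimethylsilyloxy)methyl]oxiran-2-yl}methanol
Conditions: Ti(OiPr)4 (10 mol %), D-(−)-diethyl tartrate (12 mol %), t-BuOOH, 4 Å molecular sieves, CH2Cl2, −20 °C
Reagents that add atoms: tert-butyl hydroperoxide, CC(C)(C)OO
Why: Sharpless asymmetric epoxidation of a 2-substituted allylic alcohol; the tartrate alone decides the face and thereby sets the configuration of C13.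

Step 14
Reactants: 20 (R)-{2-[(tert-butyldimethylsilyloxy)methyl]oxiran-2-yl}methanol
Product: 22 (R)-tert-butyl[(2-ethynyloxiran-2-yl)methoxy]dimethylsilane, via epoxy aldehyde 21 (not isolated)
Conditions: Dess–Martin periodinane, CH2Cl2, 0 °C; then MeC(O)C(N2)P(O)(OMe)2, K2CO3, MeOH, 0 °C to rt
Reagents that add atoms: dimethyl (1-diazo-2-oxopropyl)phosphonate, COP(=O)(OC)C(=[N+]=[N-])C(C)=O
Why: Oxidation to the non-epimerisable epoxy aldehyde and Ohira–Bestmann homologation give the terminal alkyne (C14≡C15) without touching C13.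

Step 15
Reactants: 22 (R)-tert-butyl[(2-ethynyloxiran-2-yl)methoxy]dimethylsilane
Product: 23 (3S)-3-[(tert-butyldimethylsilyloxy)methyl]-5-(phenylsulfanyl)pent-1-yn-3-ol
Conditions: PhSCH2Li (2.5 equiv; from PhSMe, n-BuLi, DABCO), THF, −78 °C to rt; aq. NH4Cl
Reagents that add atoms: (phenylsulfanyl)methyllithium, [Li]CSc1ccccc1
Why: After deprotonation of the alkyne, the sulfur-stabilised organolithium opens the 2,2-disubstituted epoxide by SN2 attack at its CH2 terminus, which adds C11 and frees the tertiary C13 hydroxyl with its configuration unchanged.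

Step 16
Reactants: 17 19-(tert-butyldimethylsilyloxy)-7-methoxy-11,12,13,14,15,16-hexanorlabd-7-en-9-one; 23 (3S)-3-[(tert-butyldimethylsilyloxy)methyl]-5-(phenylsulfanyl)pent-1-yn-3-ol
Product: 26 (13S)-16,19-bis(tert-butyldimethylsilyloxy)-13-hydroxylabd-8-en-14-yn-7-one, via trilithio reagent 24 (not isolated), via carbinol adduct 25 (not isolated)
Conditions: 23: n-BuLi (2 equiv), THF, −78 °C; lithium 4,4'-di-tert-butylbiphenylide (2.1 equiv), −78 °C; add 17, −78 to −40 °C; then 1 M aq. HCl, THF, 0 °C
Reagents that add atoms: water, O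
Why: Cohen-type reductive lithiation of the phenyl sulfide gives the primary alkyllithium (alkoxide and acetylide are spectators at −78 °C), and its Stork–Danheiser 1,2-addition to the C9 carbonyl followed by acidic hydrolysis and transposition gives the 8-en-7-one, so the configuration at C9 in 25 is irrelevant.

Step 17
Reactants: 26 (13S)-16,19-bis(tert-butyldimethylsilyloxy)-13-hydroxylabd-8-en-14-yn-7-one
Product: 27 (13S)-16,19-bis(tert-butyldimethylsilyloxy)labd-8-en-14-yne-7β,13-diol
Conditions: NaBH4, CeCl3·7H2O, MeOH, −40 °C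
Reagents that add atoms: none
Why: Luche 1,2-reduction; hydride should add axially from the α face (antiparallel to the axial C6–H), giving the pseudo-equatorial 7β-alcohol needed to direct the epoxidation.

Step 18
Reactants: 27 (13S)-16,19-bis(tert-butyldimethylsilyloxy)labd-8-en-14-yne-7β,13-diol
Product: 29 (13S)-9α,13-epoxy-16,19-bis(tert-butyldimethylsilyloxy)labd-14-yne-7β,8β-diol, via epoxy alcohol 28 (not isolated)
Conditions: VO(acac)2 (5 mol %), t-BuOOH, CH2Cl2, 0 °C; then camphorsulfonic acid (10 mol %), 0 °C to rt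
Reagents that add atoms: tert-butyl hydroperoxide, CC(C)(C)OO
Why: Hydroxyl-directed vanadium-catalysed epoxidation should deliver oxygen syn to the 7β-OH (as with steroidal 4-en-3β-ols) to give the 8β,9β-epoxide, and acid then triggers 5-exo-tet, trans-diaxial (Fürst–Plattner) opening at C9 by the C13 hydroxyl with inversion, which sets 9α-O and 8β-OH and keeps C13 as made.

Step 19
Reactants: 29 (13S)-9α,13-epoxy-16,19-bis(tert-butyldimethylsilyloxy)labd-14-yne-7β,8β-diol
Product: 30 (13S)-9α,13-epoxy-8β-hydroxy-16,19-bis(tert-butyldimethylsilyloxy)labd-14-yn-7-one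
Conditions: Dess–Martin periodinane, CH2Cl2, rt
Reagents that add atoms: none
Why: Dess–Martin oxidation converts the only secondary alcohol into the C7 ketone and cannot oxidise the tertiary C8 alcohol.

Step 20
Reactants: 30 (13S)-9α,13-epoxy-8β-hydroxy-16,19-bis(tert-butyldimethylsilyloxy)labd-14-yn-7-one
Product: 31 (13S)-8β-acetoxy-9α,13-epoxy-16,19-bis(tert-butyldimethylsilyloxy)labd-14-yn-7-one
Conditions: Ac2O, 4-(dimethylamino)pyridine, Et3N, CH2Cl2, 40 °C
Reagents that add atoms: acetic anhydride, CC(=O)OC(C)=O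
Why: Steglich-type nucleophilic catalysis acylates tertiary alcohols, and the C8 hydroxyl is the only free hydroxyl in 30.

Step 21
Reactants: 31 (13S)-8β-acetoxy-9α,13-epoxy-16,19-bis(tert-butyldimethylsilyloxy)labd-14-yn-7-one
Product: 32 (13S)-8β-acetoxy-9α,13-epoxy-16,19-dihydroxylabd-14-yn-7-one
Conditions: Bu4NF, AcOH, THF, rt
Reagents that add atoms: none
Why: Buffered fluoride removes both primary silyl ethers and should leave the tertiary acetate and the ketone intact.

Step 22
Reactants: 32 (13S)-8β-acetoxy-9α,13-epoxy-16,19-dihydroxylabd-14-yn-7-one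
Product: 33 (13S)-8β-acetoxy-9α,13;15,16-diepoxy-19-hydroxylabd-14-en-7-one (target)
Conditions: Mo(CO)6 (25 mol %), Et3N, Et2O, hν (350 nm) to preform (Et3N)Mo(CO)5; then 32, rt, dark
Reagents that add atoms: none
Why: McDonald alkynol cycloisomerisation: the terminal alkyne forms a molybdenum vinylidene that the homopropargylic C16 hydroxyl attacks at C15 (5-endo), giving the 2,3-dihydrofuran under basic conditions that spare the acid-labile spiro ether; the remote C19 hydroxyl cannot reach the alkyne and C13 is not touched.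

**Compound list**

1 | geraniol, (2E)-3,7-dimethylocta-2,6-dien-1-ol | CC(C)=CCC/C(C)=C/CO | starting material
2 | (2R,3R)-2,3-epoxygeraniol, [(2R,3R)-3-methyl-3-(4-methylpent-3-enyl)oxiran-2-yl]methanol | CC(C)=CCC[C@@]1(C)O[C@@H]1CO | intermediate
3 | tert-butyldimethylsilyl ether of 2 | CC(C)=CCC[C@@]1(C)O[C@@H]1CO[Si](C)(C)C(C)(C)C | intermediate
4 | (2R)-2-[(tert-butyldimethylsilyloxy)methyl]-2,6-dimethylhept-5-enal | O=C[C@@](C)(CO[Si](C)(C)C(C)(C)C)CCC=C(C)C | intermediate
5 | methyl (2Z,4S)-4-[(tert-butyldimethylsilyloxy)methyl]-4,8-dimethylnona-2,7-dienoate | COC(=O)/C=C\[C@@](C)(CO[Si](C)(C)C(C)(C)C)CCC=C(C)C | intermediate (not isolated)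
6 | (5S)-5-methyl-5-(4-methylpent-3-enyl)-5,6-dihydro-2H-pyran-2-one | O=C1C=C[C@@](C)(CO1)CCC=C(C)C | intermediate
7 | 3-[(3S)-3-methyl-6-oxo-3,6-dihydro-2H-pyran-3-yl]propanal | O=C1C=C[C@@](C)(CO1)CCC=O | intermediate
8 | 2-bromopentan-3-one (racemic) | CCC(=O)C(C)Br | starting material
9 | (3-oxopentan-2-yl)triphenylphosphonium bromide | CCC(=O)C(C)[P+](c1ccccc1)(c1ccccc1)c1ccccc1.[Br-] | intermediate (not isolated)
10 | 2-(triphenylphosphoranylidene)pentan-3-one | CCC(=O)C(C)=P(c1ccccc1)(c1ccccc1)c1ccccc1 | intermediate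
11 | (5S)-5-methyl-5-[(3E)-4-methyl-5-oxohept-3-enyl]-5,6-dihydro-2H-pyran-2-one | O=C1C=C[C@@](C)(CO1)CC/C=C(\C)C(=O)CC | intermediate
12 | (5S)-5-methyl-5-(4-methyl-5-oxoheptyl)-5,6-dihydro-2H-pyran-2-one, both epimers at the side-chain CHMe carbon | O=C1C=C[C@@](C)(CO1)CCCC(C)C(=O)CC | intermediate
13 | Michael adduct, 5,8a-dimethyl-5-propanoyl-4a,5,6,7,8,8a-hexahydro-1H-isochromen-3(4H)-one; cis-fused lactone, in labdane terms the 19,7-lactone with 4α-methyl, 5α-H, 10β-methyl and the propanoyl group (C9, C8, C17) equatorial on C10 | O=C1C[C@H]2[C@@](C)(CO1)CCC[C@]2(C)C(=O)CC | intermediate (not isolated)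
14 | methyl 2-[2-(hydroxymethyl)-2,6-dimethyl-6-propanoylcyclohexyl]acetate, configurations at C4, C5 and C10 as in 13 | COC(=O)C[C@H]1[C@@](C)(CO)CCC[C@]1(C)C(=O)CC | intermediate (not isolated)
15 | 19-hydroxy-11,12,13,14,15,16-hexanorlabdane-7,9-dione, drawn as the 7-hydroxy-7-en-9-one enol; trans-decalin with 4α-methyl, 4β-CH2OH, 5α-H, 10β-methyl | CC1=C(O)C[C@H]2[C@@](C)(CO)CCC[C@]2(C)C1=O | intermediate
16 | 19-hydroxy-7-methoxy-11,12,13,14,15,16-hexanorlabd-7-en-9-one | CC1=C(OC)C[C@H]2[C@@](C)(CO)CCC[C@]2(C)C1=O | intermediate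
17 | 19-(tert-butyldimethylsilyloxy)-7-methoxy-11,12,13,14,15,16-hexanorlabd-7-en-9-one | CC1=C(OC)C[C@H]2[C@@](C)(CO[Si](C)(C)C(C)(C)C)CCC[C@]2(C)C1=O | intermediate
18 | 2-methylenepropane-1,3-diol | C=C(CO)CO | starting material
19 | 2-[(tert-butyldimethylsilyloxy)methyl]prop-2-en-1-ol | C=C(CO)CO[Si](C)(C)C(C)(C)C | intermediate
20 | (R)-{2-[(tert-butyldimethylsilyloxy)methyl]oxiran-2-yl}methanol | C1[C@@](CO[Si](C)(C)C(C)(C)C)(CO)O1 | intermediate
21 | (R)-2-[(tert-butyldimethylsilyloxy)methyl]oxirane-2-carbaldehyde | C1[C@@](CO[Si](C)(C)C(C)(C)C)(C=O)O1 | intermediate (not isolated)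
22 | (R)-tert-butyl[(2-ethynyloxiran-2-yl)methoxy]dimethylsilane | C1[C@@](CO[Si](C)(C)C(C)(C)C)(C#C)O1 | intermediate
23 | (3S)-3-[(tert-butyldimethylsilyloxy)methyl]-5-(phenylsulfanyl)pent-1-yn-3-ol | c1ccccc1SCC[C@@](CO[Si](C)(C)C(C)(C)C)(C#C)O | intermediate
24 | trilithio reagent from 23 (lithium alkoxide, lithium acetylide and primary alkyllithium at C11) | [Li]CC[C@@](CO[Si](C)(C)C(C)(C)C)(C#C[Li])O[Li] | intermediate (not isolated)
25 | (13S)-16,19-bis(tert-butyldimethylsilyloxy)-7-methoxylabd-7-en-14-yne-9,13-diol, drawn as the 9β-alcohol from attack anti to C20 (configuration at C9 inconsequential) | CC1=C(OC)C[C@H]2[C@@](C)(CO[Si](C)(C)C(C)(C)C)CCC[C@]2(C)[C@]1(O)CC[C@@](CO[Si](C)(C)C(C)(C)C)(C#C)O | intermediate (not isolated)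
26 | (13S)-16,19-bis(tert-butyldimethylsilyloxy)-13-hydroxylabd-8-en-14-yn-7-one | CC1=C(CC[C@@](CO[Si](C)(C)C(C)(C)C)(C#C)O)[C@@]2(C)CCC[C@](C)(CO[Si](C)(C)C(C)(C)C)[C@@H]2CC1=O | intermediate
27 | (13S)-16,19-bis(tert-butyldimethylsilyloxy)labd-8-en-14-yne-7β,13-diol | CC1=C(CC[C@@](CO[Si](C)(C)C(C)(C)C)(C#C)O)[C@@]2(C)CCC[C@](C)(CO[Si](C)(C)C(C)(C)C)[C@@H]2C[C@@H]1O | intermediate
28 | (13S)-8β,9β-epoxy-16,19-bis(tert-butyldimethylsilyloxy)labd-14-yne-7β,13-diol | C[C@]12[C@@H](O)C[C@H]3[C@@](C)(CO[Si](C)(C)C(C)(C)C)CCC[C@]3(C)[C@]1(O2)CC[C@@](CO[Si](C)(C)C(C)(C)C)(C#C)O | intermediate (not isolated)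
29 | (13S)-9α,13-epoxy-16,19-bis(tert-butyldimethylsilyloxy)labd-14-yne-7β,8β-diol | C[C@]1(O)[C@@H](O)C[C@H]2[C@@](C)(CO[Si](C)(C)C(C)(C)C)CCC[C@]2(C)[C@@]12CC[C@@](CO[Si](C)(C)C(C)(C)C)(C#C)O2 | intermediate
30 | (13S)-9α,13-epoxy-8β-hydroxy-16,19-bis(tert-butyldimethylsilyloxy)labd-14-yn-7-one | C[C@]1(O)C(=O)C[C@H]2[C@@](C)(CO[Si](C)(C)C(C)(C)C)CCC[C@]2(C)[C@@]12CC[C@@](CO[Si](C)(C)C(C)(C)C)(C#C)O2 | intermediate
31 | (13S)-8β-acetoxy-9α,13-epoxy-16,19-bis(tert-butyldimethylsilyloxy)labd-14-yn-7-one | CC(=O)O[C@@]1(C)C(=O)C[C@H]2[C@@](C)(CO[Si](C)(C)C(C)(C)C)CCC[C@]2(C)[C@@]12CC[C@@](CO[Si](C)(C)C(C)(C)C)(C#C)O2 | intermediate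
32 | (13S)-8β-acetoxy-9α,13-epoxy-16,19-dihydroxylabd-14-yn-7-one | CC(=O)O[C@@]1(C)C(=O)C[C@H]2[C@@](C)(CO)CCC[C@]2(C)[C@@]12CC[C@@](CO)(C#C)O2 | intermediate
33 | (13S)-8β-acetoxy-9α,13;15,16-diepoxy-19-hydroxylabd-14-en-7-one | CC(=O)O[C@@]1(C)C(=O)C[C@H]2[C@@](C)(CO)CCC[C@]2(C)[C@@]12CC[C@@]1(C=COC1)O2 | target

**Step count and risks**

Total step count: 22. Longest linear sequence: 17 steps (steps 1–5, 7–11 and 16–22, from geraniol).

Steps most likely to fail:

1. Step 9 (key step). The Michael addition is reversible, so during the warm methoxide stage retro-Michael equilibration could feed the C10-epimeric adduct, which would close to a cis-fused dione; the enolate may also discriminate poorly between the two orientations at C10. The fallback sets out from 11 and comes back at 15. The enone carbonyl of 11 is reduced (NaBH4, CeCl3·7H2O, MeOH) to the allylic alcohol F1. Fe(acac)3 and PhSiH3 in EtOH at 60 °C then convert the trisubstituted alkene by hydrogen-atom transfer into the tertiary C10 radical, which closes ring A irreversibly by 6-exo Giese addition to lactone carbon C5 and gives the bicyclic carbinol F2, the bulky CH(OH)Et group lying equatorial. Dess–Martin oxidation of F2 gives 13, now isolated, and NaOMe in MeOH closes ring B to 15.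

2. Step 16. The strongly basic trilithio reagent may γ-enolise the hindered vinylogous ester (or engage through its acetylide end) instead of adding to the C9 carbonyl flanked by quaternary C10. The fallback sets out from 17 and 23 and comes back at 26. γ-Deprotonation of 17 with LiN(iPr)2 and O-triflation with PhNTf2 give the dienyl triflate F3. Sulfide 23 is S-methylated (MeOSO2CF3) and the sulfonium salt is displaced with NaI to give the iodide F4, and zinc insertion (Zn, LiCl, THF) gives the alkylzinc iodide F5. Negishi coupling of F5 with F3 (Pd(OAc)2, 2-dicyclohexylphosphino-2',6'-dimethoxybiphenyl, THF) gives the dienol ether F6, and aqueous HCl hydrolyses F6 to 26.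

3. Step 20. Acyl transfer to the axial tertiary C8 hydroxyl, which is flanked by the spiro centre C9 and 1,3-diaxial to the C20 methyl, may be too slow, and forcing basic conditions could start an α-ketol rearrangement. The fallback sets out from 29 and comes back at 31. The cis-7β,8β-diol of 29 is tied up with MeC(OMe)3 and pyridinium p-toluenesulfonate as the cyclic methyl orthoacetate F7. Mild aqueous acetic acid opens it under stereoelectronic control to the axial ester, the 8β-acetate 7β-alcohol F8, and prompt Dess–Martin oxidation of the remaining secondary alcohol gives 31 directly, bypassing 30.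

Further compounds
F1 | step 9 | (5S)-5-[(3E)-5-hydroxy-4-methylhept-3-enyl]-5-methyl-5,6-dihydro-2H-pyran-2-one (carbinol epimers) | O=C1C=C[C@@](C)(CO1)CC/C=C(\C)C(O)CC
F2 | step 9 | 5-(1-hydroxypropyl)-5,8a-dimethyl-4a,5,6,7,8,8a-hexahydro-1H-isochromen-3(4H)-one, ring configurations as in 13 (carbinol epimers) | O=C1C[C@H]2[C@@](C)(CO1)CCC[C@]2(C)C(O)CC
F3 | step 16 | 19-(tert-butyldimethylsilyloxy)-7-methoxy-11,12,13,14,15,16-hexanorlabda-6,8-dien-9-yl trifluoromethanesulfonate | CC1=C(OS(=O)(=O)C(F)(F)F)[C@@]2(C)CCC[C@](C)(CO[Si](C)(C)C(C)(C)C)[C@@H]2C=C1OC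
F4 | step 16 | (3S)-3-[(tert-butyldimethylsilyloxy)methyl]-5-iodopent-1-yn-3-ol | ICC[C@@](CO[Si](C)(C)C(C)(C)C)(C#C)O
F5 | step 16 | alkylzinc iodide from F4 | I[Zn]CC[C@@](CO[Si](C)(C)C(C)(C)C)(C#C)O
F6 | step 16 | (13S)-16,19-bis(tert-butyldimethylsilyloxy)-7-methoxylabda-6,8-dien-14-yn-13-ol | CC1=C(CC[C@@](CO[Si](C)(C)C(C)(C)C)(C#C)O)[C@@]2(C)CCC[C@](C)(CO[Si](C)(C)C(C)(C)C)[C@@H]2C=C1OC
F7 | step 20 | 7β,8β-O-(1-methoxyethylidene) derivative (cyclic methyl orthoacetate) of 29 | C[C@]12OC(C)(OC)O[C@H]1C[C@H]3[C@@](C)(CO[Si](C)(C)C(C)(C)C)CCC[C@]3(C)[C@@]24CC[C@@](CO[Si](C)(C)C(C)(C)C)(C#C)O4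
F8 | step 20 | (13S)-8β-acetoxy-9α,13-epoxy-16,19-bis(tert-butyldimethylsilyloxy)labd-14-yn-7β-ol | CC(=O)O[C@@]1(C)[C@@H](O)C[C@H]2[C@@](C)(CO[Si](C)(C)C(C)(C)C)CCC[C@]2(C)[C@@]12CC[C@@](CO[Si](C)(C)C(C)(C)C)(C#C)O2
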